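## Structural features

The target is a pentacycle. Ring A (C1–C5, C10), ring B (C5–C10), a cyclobutane (C1, C10, C9, C11), ring C (C8, C9, C11–C14) and a spiro-cyclopropane (C13, C15, C17) are packed around two hub atoms: C10 is shared by ring A, ring B and the cyclobutane, and C9 by ring B, ring C and the cyclobutane. Eleven stereocentres (C1, C5–C13, C15) form one unbroken array, and four of them are fully substituted (C9, C10, C11, C13). Ring A/ring B, ring B/cyclobutane, ring B/ring C and ring C/cyclobutane are cis-fused, but H1 and the C10 methyl lie on opposite faces, so the cyclobutane is trans-fused to ring A. The oxygens on C6, C7 and C9 share the convex face of ring B with the angular methyl and H5. The 9-OH, 11-OH and 12-OAc groups and the cyclopropane methylene C17 share the convex face of ring C, with the C15 methyl turned toward C12. Fragile elements are the C9–OH/C14=O β-hydroxy ketone (retro-aldol, C8 epimerisation), the cis tertiary diol on the four-membered ring (a carbonyl at C12 beside a free 9-OH would open the cyclobutane by retro-aldol), the spiro-cyclopropyl ketone, and two secondary acetates next to a free secondary 7-OH. The real difficulty is the trans C1–C10 junction in a cyclobutane that also carries two vicinal tertiary alcohols. The key step uses the fact that the C1–C11 bond can be made last, by sliding C1 from a carbonyl carbon (C12) onto C11 inside a five-membered ring C10–C9–C11–C12–C1 that is trans-fused to ring A without strain.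

## Logic of the disconnections

34 ⇒ 29 (through 33, 32, 31, 30). Only C–O and oxidation-level changes are undone: the C14 ketone, the free 7-OH and the C3 ketone are unmasked last, and the acetyl C–O bonds at C6 and C12 are cut. The C9–OH/C14=O aldol array is reserved for the end because it does not tolerate base. The forward steps need C6 and C12 to be the only free secondary hydroxyls at the acylation stage; an acetal across O6/O7 was rejected because it would leave an unselective mono-acetylation as the final step.

29 ⇒ 28. The C13–C17 and C15–C17 bonds of the cyclopropane are cut. This reduces the spiro centre and C15 to one alkene geometry plus a directing hydroxyl. The forward step needs the ethylidene methyl cis to C12 and the 12-OH on the convex face.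

28 ⇒ 27. The C12–C13 bond of ring C and the C15–C16 bond (methyl) are cut together. One organometallic step would then close ring C, fix the alkene geometry by syn addition and set C12. It replaces a Claisen-type closure to a 12,14-diketone, in which C12 and C14 are not distinguished and the ethylidene geometry is not set. The forward step needs a free terminal alkyne and an aldehyde in one molecule and chelation between O11 and the aldehyde oxygen.

27 ⇒ 24 (through 26 and 25). The C11–O bond is cut, the C12 aldehyde is returned to the ester and the alkyne to its C-silyl form. C11 is the only enolisable position of the ester, so the quaternary carbinol reduces to a face-selective enolate oxidation. The forward steps need exo attack and an O9 protecting group that cannot migrate to O11.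

24 ⇒ 22 (through 23). The cyclobutane bond C1–C11 is cut and C1 is re-attached to C12. The strained trans-bicyclo[4.2.0] unit becomes a trans-hydrindanone, in which the trans junction is ordinary. The forward step needs the diazo group on C11 and retention at the migrating C1.

22 ⇒ 18 (through 20 and 19). The diazo C=N bond, the O9 ether and then the C9–C11 bond are cut. The tricycle falls back to a cis-decalin with a C9 ketone and a C1 acetyl group. The forward aldol needs the acetyl trans to C9 on ring A, a kinetic enolate at the methyl group, and no equilibration at C1 or C8.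

18 ⇒ 14 (through 17 and 16). The acetyl is traced to a vinyl group, the C3 ketal to the ketone, and the C1–C12 bond is cut as a conjugate addition to a ring A enone. The forward addition has to come anti to the C10–C9 bond.

14 ⇒ 11 + 12. The C8–C14 bond is cut as an aldol; C8 is the only enolisable carbon of 11. The three-carbon ynal 12 brings C14, C13 and C15 at once. It replaces an isopropenyl group on C8, which would not survive the osmylation that sets C6/C7 and would leave ring C two carbons short of the ethylidene.

11 ⇒ 8 (through 10 and 9). The two O-protecting groups and then both C–O bonds at C6 and C7 are cut as a syn-dihydroxylation. The forward step needs attack on the convex face, chemoselectivity over the ring A enone, and a reactivity difference between 6-OH and 7-OH.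

8 ⇒ 4 (through 7, 6 and 5). The ring A enone is traced to its silyl enol ether, the C6=C7 alkene to a C6 ketone, and C7–H to C7–OMe. The oxygen pattern of the quinone is needed only to steer the cycloaddition. Hydride reduction at C6 would place the hydroxyl on the concave face, so C6 and C7 are deoxygenated and re-oxidised. The forward steps need C6/C9 chemoselectivity and no epimerisation at C5.

4 ⇒ 2 + 3, and 2 ⇒ 1. The C1–C10 and C4–C5 bonds are cut as a Diels–Alder reaction, which gives ring A, the cis junction, the quaternary C10 and the absolute configuration in one step. The forward step needs site-, regio- and enantiocontrol with a hindered diene.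

## Other disconnections considered

Alternative 1: The C6–C7 bond is cut, so ring B is closed last by reductive coupling of two formyl groups on C5 and C8 of the seco-dialdehyde A1, giving the diol A2.
- In its favour: a SmI2 pinacol closure forms ring B and both carbinol centres in one step, normally cis through a chelated diketyl, and no O6/O7 protection has to be carried through the route. On this point it is better than the chosen plan, which carries O6/O7 protection from step 8 to step 27.
- Against it: A1 already contains the cyclobutane, ring C and the cyclopropane, so the trans ring A/cyclobutane junction has to be solved elsewhere. The C8 aldehyde is β to the free 9-OH (retro-aldol, epimerisation) and the C5 aldehyde is neopentyl on both sides. The C3 ketone competes for SmI2, and C14 has to be masked as a silyl ether and re-oxidised. A2 has a free 6,7-diol, so the 6-OAc/7-OH differentiation is left to a late, unselective acylation.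
- Comparison: the cis relationship is as secure as in the osmylation of 8, but the face of the diol is set only by the folding of a flexible chain, whereas in 8 the C5–C4 bond blocks one face. Step economy is better for ring B alone and worse for everything that must precede A1.

Alternative 2: The C5–C10 and C8–C9 bonds are cut; the triene A3 (a C14 dienone tethered to a 1-siloxy-2-methylcyclobutene) would cyclise on heating to A4.
- In its favour: two rings, two bonds and four stereocentres (C5, C8, C9, C10) in one step. The electron-poor diene and the strained electron-rich dienophile are electronically matched. A4 carries the C6=C7 alkene, so the diol can be set by the same osmylation as in the chosen plan (equal). In bonds made per step it is better than the chosen plan.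
- Against it: both new bonds end at fully substituted or neopentyl carbons. Thermal electrocyclic opening of the cyclobutene and vinylcyclopropane-type rearrangement of the spiro-cyclopropyl ketone compete at the temperatures needed. The C1 configuration has to be built into A3, so the trans junction is moved into the synthesis of an enantiopure tetrasubstituted cyclobutene. Ring A is still open in A4 and would have to be closed trans onto an existing cyclobutane.
- Comparison: the chosen plan makes the trans junction from an unstrained ring by contraction; A4 needs a six-membered ring forced trans across a four-membered one. Endo/exo and facial control in A3 are open questions, whereas the Wolff shift is stereospecific.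

Alternative 3: The C13–C15 bond is cut; the epoxy cyclobutanol A5 would rearrange under BF3·OEt2 to the spiro-cyclopropyl ketone A6.
- In its favour: the 1,2-shift is anti to the epoxide C–O bond and therefore stereospecific at C13, with C15 retained, which is equal to the directed Simmons–Smith step. It gives the C14 ketone and a free, differentiated 12-OH at once, so it is better than the chosen end game in redox and protecting-group economy (no silyl removal and oxidation at C14).
- Against it: A5 needs a cyclobutanol fused to ring C with a defined methyl centre and a tetrasubstituted epoxide beside two tertiary alcohols. Migration of C8 instead of C15, cyclopropylcarbinyl cation equilibria and Lewis-acid ionisation of the cyclobutane diol are competing pathways. The step acts on the periphery and leaves the trans-fused cyclobutane unsolved.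
- Comparison: both plans rest on a stereospecific 1,2-shift. The chosen plan uses it for the junction that has no other good solution; alternative 3 uses it for a subunit that a directed cyclopropanation can also deliver.

Key step: step 17

Assumption: the (R)-configured oxazaborolidinium ion is taken to expose the diene-approach face that leads to 4 as drawn (its mirror image is used otherwise), and the C14 carbinol of 13–32 is drawn as the anti-aldol epimer although its configuration is erased in step 26.

## Route

Step 1
Reactants: 1 4-methylpent-1-en-3-one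
Product: 2 triisopropyl[(4-methylpenta-1,3-dien-3-yl)oxy]silane
Conditions: iPr3SiOTf, Et3N, CH2Cl2, 0 °C
Reagents that add atoms: triisopropylsilyl triflate CC(C)[Si](C(C)C)(C(C)C)OS(=O)(=O)C(F)(F)F
Why: Silyl triflate/amine enol silylation; the isopropyl methine is the only enolisable position, so the tetrasubstituted enol ether, i.e. the 2-silyloxy diene, is the only product possible.

Step 2
Reactants: 2 silyloxy diene; 3 2-methoxy-5-methyl-1,4-benzoquinone
Product: 4 cis-fused adduct (6,9-dione with 7-methoxy-7-ene and 3-silyl enol ether)
Conditions: 20 mol % (R)-1-(2-methylphenyl)-3,3-diphenyl-oxazaborolidinium bis(trifluoromethylsulfonyl)imide (C24H25BNO+ C2F6NO4S2−), CH2Cl2, −78 → −40 °C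
Reagents that add atoms: none
Why: Enantioselective Diels–Alder reaction under chiral cationic boron catalysis; the methoxy group deactivates its own double bond, so the methyl-bearing C=C reacts. Activation of the more basic vinylogous-ester carbonyl makes the CH carbon the electrophilic end, which pairs with the nucleophilic CMe2 end of the diene and avoids vicinal quaternary carbons. Suprafacial addition sets H5 and the C10 methyl cis, and the catalyst face sets the absolute configuration.

Step 3
Reactants: 4 Diels–Alder adduct
Product: 5 cis-decalin-6,9-dione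
Conditions: SmI2 (4.5 equiv), THF/MeOH, −78 → 0 °C
Reagents that add atoms: none
Why: Divalent samarium reduces the ene-dione C=C and then cleaves the C7–OMe bond α to the C6 ketone (reductive cleavage of an α-hetero-substituted ketone). No stereocentre is formed, and the short, cold, weakly basic conditions are chosen to leave C5 unepimerised.

Step 4
Reactants: 5 6,9-dione
Product: 6 C6 tosylhydrazone
Conditions: TsNHNH2 (1.05 equiv), THF, 4 Å MS, rt
Reagents that add atoms: 4-methylbenzenesulfonohydrazide Cc1ccc(cc1)S(=O)(=O)NN
Why: Hydrazone condensation; C6 has a tertiary neighbour while C9 is shielded by the quaternary C10, so only C6 should condense, with the sulfonamide turned toward the less substituted C7.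

Step 5
Reactants: 6 tosylhydrazone
Product: 7 6-ene-9-ketone
Conditions: LiN(iPr)2 (3.5 equiv), THF, −78 → 0 °C; then H2O
Reagents that add atoms: none
Why: Shapiro reaction; metallation syn to the sulfonamide at the C7 methylene, loss of sulfinate and N2, and protonation of the vinyl-lithium place the alkene at C6=C7. The C9 ketone is held as its enolate and returns by α-protonation, so the β,γ-position of the alkene is kept and C5 is untouched.

Step 6
Reactants: 7 6-ene-9-ketone
Product: 8 1,6-diene-3,9-dione
Conditions: Pd(OAc)2 (1.1 equiv), MeCN, 40 °C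
Reagents that add atoms: none
Why: Saegusa–Ito oxidation of the silyl enol ether; C4 is quaternary, so β-hydride loss can only occur from C1 and gives the ring A enone without touching the C9 ketone or the isolated alkene.

Step 7
Reactants: 8 dienedione
Product: 9 6,7-cis-diol
Conditions: OsO4 (2 mol %), NMO, acetone/H2O, 0 °C → rt
Reagents that add atoms: osmium tetroxide O=[Os](=O)(=O)=O; 4-methylmorpholine N-oxide C[N+]1([O-])CCOCC1; water O
Why: Catalytic osmium tetroxide syn-dihydroxylation; the electron-rich isolated cis-alkene reacts well before the hindered, electron-poor enone. The reagent adds anti to the allylic C5–C4 bond, i.e. on the convex face that carries H5 and the angular methyl, which sets C6 and C7 together.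

Step 8
Reactants: 9 diol
Product: 10 7-O-silyl ether
Conditions: tBuMe2SiCl, imidazole, DMF, 0 °C
Reagents that add atoms: tert-butyldimethylsilyl chloride CC(C)(C)[Si](C)(C)Cl
Why: Selective silylation; 7-OH has a methylene neighbour (C8), whereas 6-OH sits beside C5 with its two quaternary neighbours, so the bulky silyl chloride should take O7 only.

Step 9
Reactants: 10 7-O-silyl ether
Product: 11 6-O-benzyloxymethyl 7-O-silyl dienedione
Conditions: BnOCH2Cl, iPr2NEt, nBu4NI (cat.), CH2Cl2, 40 °C
Reagents that add atoms: benzyl chloromethyl ether ClCOCc1ccccc1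
Why: Alkoxymethylation of the remaining secondary alcohol with an oxocarbenium-type electrophile; the amine base is too weak to cause O7→O6 silyl migration or β-elimination at the C9 ketone.

Step 10
Reactants: 11 protected dienedione; 12 3-(trimethylsilyl)prop-2-ynal
Product: 14 C8 side-chain ketone (14-triethylsilyloxy), via lithium aldolate 13 (not isolated)
Conditions: LiN(SiMe3)2, THF, −78 °C; 12; then Et3SiOTf, −78 °C
Reagents that add atoms: triethylsilyl triflate CC[Si](CC)(CC)OS(=O)(=O)C(F)(F)F
Why: Lithium-enolate aldol addition with in-situ O-silylation; C8 is the only acidic carbon (the ring A enone has no α′- or γ-hydrogen) and the ynal cannot enolise. The aldehyde approaches anti to the vicinal 7-silyloxy group, which sets C8, and a closed chair transition state gives the anti carbinol at C14, which is lost later. Silylation at −78 °C prevents retro-aldol.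

Step 11
Reactants: 14 enone ketone
Product: 16 1-vinyl-3,9-dione, via trimethylsilyl enol ether 15 (not isolated)
Conditions: CH2=CHMgBr, CuI (20 mol %), Me3SiCl, THF, −78 → −40 °C; aq. citric acid
Reagents that add atoms: vinylmagnesium bromide C=C[Mg]Br; chlorotrimethylsilane C[Si](C)(C)Cl (in 15 only)
Why: Copper-catalysed conjugate addition accelerated by silyl chloride; attack is axial on the half-chair in which the C10–C9 bond is axial, i.e. anti to C9 and beside the equatorial angular methyl. The other axial trajectory is blocked by the axial C5–C6 bond. This places the vinyl group trans to C9 and sets C1.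

Step 12
Reactants: 16 1-vinyl-3,9-dione
Product: 17 3-dioxolane
Conditions: (Me3SiOCH2)2, Me3SiOTf (5 mol %), CH2Cl2, −78 → −20 °C
Reagents that add atoms: 1,2-bis(trimethylsilyloxy)ethane C[Si](C)(C)OCCO[Si](C)(C)C
Why: Silyl-triflate-catalysed aprotic ketalisation; C3 has one methylene neighbour, while C9 lies between the quaternary C10 and the branched C8, so only C3 should react. The silyl ethers, acetal ether and alkenes are inert under these conditions.

Step 13
Reactants: 17 vinyl ketal
Product: 18 1-acetyl compound
Conditions: PdCl2 (20 mol %), Cu(OAc)2 (40 mol %), O2 (1 atm), DMA/H2O, rt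
Reagents that add atoms: water O
Why: Wacker-type oxidation; divalent palladium activates the monosubstituted alkene and water attacks the internal carbon, giving the methyl ketone. The silylalkyne is a poor substrate, and the acetate buffer protects the ketal and silyl ethers.

Step 14
Reactants: 18 1-acetyl compound
Product: 19 tricyclic 9-hydroxy-12-ketone (trans-hydrindanone)
Conditions: LiN(iPr)2 (1.1 equiv), THF, −78 → −40 °C; AcOH, −78 °C
Reagents that add atoms: none
Why: Kinetic intramolecular aldol addition (5-exo-trig with the enolate outside the new ring); the methyl group is deprotonated fastest and C11 reaches C9 from the ring B face on which C1 sits. The hydroxyl therefore falls cis to the angular methyl, and the equatorial acetyl and equatorial C10–C9 bond close to the trans-fused five-membered ketone. The cold acid quench keeps C1 and C8 from equilibrating.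

Step 15
Reactants: 19 tertiary alcohol
Product: 20 9-O-benzyloxymethyl ketone
Conditions: BnOCH2Cl, iPr2NEt, nBu4NI, ClCH2CH2Cl, 50 °C
Reagents that add atoms: benzyl chloromethyl ether ClCOCc1ccccc1
Why: Alkoxymethylation of the hindered tertiary alcohol under non-enolising conditions; this blocks retro-aldol in the next steps. An acetal-type group, unlike a silyl group, cannot later migrate to the neighbouring O11.

Step 16
Reactants: 20 protected ketone
Product: 22 tricyclic 11-diazo-12-ketone, via trifluoroacetyl ketone 21 (not isolated)
Conditions: LiN(SiMe3)2, THF, −78 °C; CF3CO2CH2CF3; aq. HCl work-up; then MeSO2N3, Et3N, H2O, MeCN, rt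
Reagents that add atoms: 2,2,2-trifluoroethyl trifluoroacetate FC(F)(F)COC(=O)C(F)(F)F (in 21 only); methanesulfonyl azide CS(=O)(=O)N=[N+]=[N-]
Why: Deacylative Regitz diazo transfer; the bulky amide removes a proton from the C11 methylene rather than the ring-fusion methine C1, and the enolised trifluoroacetyl ketone then shields C1 from epimerisation. Only C11 can accept the diazo group, because C1 is a methine and C9 is quaternary.

Step 17
Reactants: 22 tricyclic 11-diazo-12-ketone
Product: 24 trans-fused cyclobutane C11 methyl ester, via ketene 23 (not isolated)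
Conditions: hν (365 nm), MeOH/THF 4:1, 20 °C
Reagents that add atoms: methanol CO
Why: Photochemical Wolff rearrangement, with the ring contraction of 2-diazocyclopentanones to cyclobutanecarboxylates as the closest known case. Excitation expels N2 while C1 moves from the carbonyl carbon C12 to C11; the ring holds the diazo ketone in the s-cis geometry from which loss of nitrogen and the shift are concerted, so no free carbene should be available for insertion. The four-membered ring is closed by this 1,2-shift within the existing five-membered ring (a contraction, not an end-to-end cyclisation), forming C1–C11 and leaving C12 outside the ring as ketene 23. C1 migrates with retention, so the trans relationship between H1 and the C10 methyl passes from the unstrained trans-hydrindanone into the cyclobutane. Methanol adds to the ketene, and protonation of the resulting enol at C11 from the exo face sets the one new stereocentre. That centre is replaced in step 18, so its epimer is harmless. The step needs the Wolff shift to win over O–H and C–H insertion and 1,2-hydrogen shift; the fixed s-cis geometry, the quaternary C9 (no migrating hydrogen) and the nucleophilic solvent secure this. The 365 nm light is absorbed by the diazo ketone only.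

Step 18
Reactants: 24 cyclobutane ester
Product: 25 11-hydroxy ester
Conditions: KN(SiMe3)2, THF, −78 °C; 2-(phenylsulfonyl)-3-phenyloxaziridine; AcOH, −78 °C
Reagents that add atoms: 2-(phenylsulfonyl)-3-phenyloxaziridine O=S(=O)(N1OC1c1ccccc1)c1ccccc1
Why: Oxidation of an ester enolate by an N-sulfonyloxaziridine; C11 carries the only acidic hydrogen. The oxidant approaches from the exo face, away from ring B and the C8 side chain, so the new hydroxyl is cis to O9.

Step 19
Reactants: 25 11-hydroxy ester
Product: 26 terminal alkyne
Conditions: K2CO3 (cat.), MeOH, 0 °C → rt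
Reagents that add atoms: none
Why: Methanolysis of the C(sp)–Si bond; silyl ethers, acetal ethers and the ketal are stable. The O9 ether prevents retro-aldol opening of the 2-oxy-cyclobutane ester under the basic conditions.

Step 20
Reactants: 26 alkyne ester
Product: 27 α-hydroxy aldehyde
Conditions: iBu2AlH (2.5 equiv), CH2Cl2, −78 °C; aq. NaKC4H4O6
Reagents that add atoms: none
Why: Half-reduction of an ester; the aluminium alkoxide formed at O11 chelates the tetrahedral intermediate, which collapses to the aldehyde only on work-up. C11 is quaternary, so the aldehyde cannot enolise.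

Step 21
Reactants: 27 ynal
Product: 28 tetracyclic allylic alcohol (13-ethylidene with methyl cis to C12)
Conditions: Ni(cod)2 (15 mol %), Me2Zn (4 equiv), THF, 0 °C → rt
Reagents that add atoms: dimethylzinc C[Zn]C
Why: Nickel-catalysed alkylative ynal cyclisation (6-exo-dig); zerovalent nickel joins the alkyne and aldehyde in an oxanickelacyclopentene, methyl passes from zinc to nickel and reductive elimination puts it on C15 cis to the new C12–C13 bond. The zinc alkoxide at O11 chelates the aldehyde oxygen, so ring closure should give the cis-11,12-diol with H12 turned into the concave pocket.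

Step 22
Reactants: 28 allylic alcohol
Product: 29 spiro-cyclopropane
Conditions: Et2Zn, CH2I2, CH2Cl2, 0 °C
Reagents that add atoms: diiodomethane ICI
Why: Hydroxyl-directed Simmons–Smith cyclopropanation; allylic strain with the cis methyl holds the C12 alkoxide perpendicular to the alkene, so the zinc carbenoid delivers CH2 to the convex face. The addition is stereospecific, so C13 and C15 are set with the methyl still cis to C12.

Step 23
Reactants: 29 bis(benzyloxymethyl) ether
Product: 30 6,9,11,12-tetraol
Conditions: H2 (1 atm), Pd(OH)2/C, EtOAc, rt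
Reagents that add atoms: none
Why: Hydrogenolysis of both benzylic C–O bonds followed by loss of formaldehyde from the hemiformals; no alkene remains, and the silyl ethers, ketal and cyclopropane are inert in ethyl acetate.

Step 24
Reactants: 30 tetraol
Product: 31 6,12-diacetate
Conditions: Ac2O, pyridine, DMAP (cat.), rt → 40 °C
Reagents that add atoms: acetic anhydride CC(=O)OC(C)=O
Why: Nucleophile-catalysed acylation; only the secondary hydroxyls at C6 and C12 are free, and the tertiary cyclobutanols should not react under these conditions.

Step 25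
Reactants: 31 diacetate
Product: 32 14-alcohol
Conditions: HF·pyridine, pyridine, THF, 0 °C
Reagents that add atoms: none
Why: Selective desilylation; a triethylsilyl ether is cleaved much faster than a tert-butyldimethylsilyl ether by buffered fluoride, which frees O14 only.

Step 26
Reactants: 32 14-alcohol
Product: 33 14-ketone
Conditions: (COCl)2, Me2SO, CH2Cl2, −78 °C; Et3N, −78 → −20 °C
Reagents that add atoms: none
Why: Swern oxidation; an activated-sulfoxide oxidant does not cleave the cis tertiary diol, and the low temperature protects the new β-hydroxy ketone from retro-aldol. C8 stays cis because only a cis-fused ring C is possible on this cage.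

Step 27
Reactants: 33 protected ketone
Product: 34 CNP0157858.2
Conditions: 48 % aq. HF, MeCN, 0 °C → rt
Reagents that add atoms: water O
Why: Acidic fluoride deprotection; the last silyl ether is cleaved and the dioxolane is hydrolysed in the same medium, which is mild enough to leave both acetates and the cyclopropyl ketone intact.

## Compound list

1 | 4-methylpent-1-en-3-one | CC(C)C(=O)C=C | starting material
2 | triisopropyl[(4-methylpenta-1,3-dien-3-yl)oxy]silane | CC(C)=C(O[Si](C(C)C)(C(C)C)C(C)C)C=C | intermediate
3 | 2-methoxy-5-methyl-1,4-benzoquinone | COC1=CC(=O)C(C)=CC1=O | starting material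
4 | cis-fused adduct: 7-methoxy-7-ene-6,9-dione with 3-triisopropylsilyl enol ether; H5 and 10-methyl cis | O=C1C(OC)=CC(=O)[C@@]2(C)CC=C(O[Si](C(C)C)(C(C)C)C(C)C)C(C)(C)[C@@H]12 | intermediate
5 | cis-decalin-6,9-dione with 3-silyl enol ether | O=C1CCC(=O)[C@@]2(C)CC=C(O[Si](C(C)C)(C(C)C)C(C)C)C(C)(C)[C@@H]12 | intermediate
6 | C6 tosylhydrazone, sulfonamide syn to C7 | Cc1ccc(cc1)S(=O)(=O)N/N=C1\CCC(=O)[C@@]2(C)CC=C(O[Si](C(C)C)(C(C)C)C(C)C)C(C)(C)[C@@H]12 | intermediate
7 | 6-ene-9-ketone with 3-silyl enol ether | C1=CCC(=O)[C@@]2(C)CC=C(O[Si](C(C)C)(C(C)C)C(C)C)C(C)(C)[C@@H]12 | intermediate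
8 | 1,6-diene-3,9-dione | C1=CCC(=O)[C@@]2(C)C=CC(=O)C(C)(C)[C@@H]12 | intermediate
9 | 6,7-cis-diol, both hydroxyls cis to H5 and the 10-methyl | O[C@@H]1[C@H](O)CC(=O)[C@@]2(C)C=CC(=O)C(C)(C)[C@@H]12 | intermediate
10 | 7-O-tert-butyldimethylsilyl ether of 9 | O[C@@H]1[C@H](O[Si](C)(C)C(C)(C)C)CC(=O)[C@@]2(C)C=CC(=O)C(C)(C)[C@@H]12 | intermediate
11 | 6-O-benzyloxymethyl 7-O-silyl 1-ene-3,9-dione | c1ccccc1COCO[C@@H]1[C@H](O[Si](C)(C)C(C)(C)C)CC(=O)[C@@]2(C)C=CC(=O)C(C)(C)[C@@H]12 | intermediate
12 | 3-(trimethylsilyl)prop-2-ynal | O=CC#C[Si](C)(C)C | starting material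
13 | lithium aldolate at C14, C8 side chain trans to O7 | c1ccccc1COCO[C@@H]1[C@H](O[Si](C)(C)C(C)(C)C)[C@@H]([C@@H]([O-])C#C[Si](C)(C)C)C(=O)[C@@]2(C)C=CC(=O)C(C)(C)[C@@H]12.[Li+] | intermediate (not isolated)
14 | C8-[1-(triethylsilyloxy)-3-(trimethylsilyl)prop-2-ynyl] 1-ene-3,9-dione | c1ccccc1COCO[C@@H]1[C@H](O[Si](C)(C)C(C)(C)C)[C@@H]([C@@H](O[Si](CC)(CC)CC)C#C[Si](C)(C)C)C(=O)[C@@]2(C)C=CC(=O)C(C)(C)[C@@H]12 | intermediate
15 | 1-vinyl 3-trimethylsilyl enol ether, vinyl cis to the 10-methyl | c1ccccc1COCO[C@@H]1[C@H](O[Si](C)(C)C(C)(C)C)[C@@H]([C@@H](O[Si](CC)(CC)CC)C#C[Si](C)(C)C)C(=O)[C@@]2(C)[C@H](C=C)C=C(O[Si](C)(C)C)C(C)(C)[C@@H]12 | intermediate (not isolated)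
16 | 1-vinyl-3,9-dione | c1ccccc1COCO[C@@H]1[C@H](O[Si](C)(C)C(C)(C)C)[C@@H]([C@@H](O[Si](CC)(CC)CC)C#C[Si](C)(C)C)C(=O)[C@@]2(C)[C@H](C=C)CC(=O)C(C)(C)[C@@H]12 | intermediate
17 | 1-vinyl 3-dioxolane 9-ketone | c1ccccc1COCO[C@@H]1[C@H](O[Si](C)(C)C(C)(C)C)[C@@H]([C@@H](O[Si](CC)(CC)CC)C#C[Si](C)(C)C)C(=O)[C@@]2(C)[C@H](C=C)CC3(OCCO3)C(C)(C)[C@@H]12 | intermediate
18 | 1-acetyl 3-dioxolane 9-ketone, acetyl trans to C9 | c1ccccc1COCO[C@@H]1[C@H](O[Si](C)(C)C(C)(C)C)[C@@H]([C@@H](O[Si](CC)(CC)CC)C#C[Si](C)(C)C)C(=O)[C@@]2(C)[C@H](C(C)=O)CC3(OCCO3)C(C)(C)[C@@H]12 | intermediate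
19 | tricyclic 9-hydroxy-12-ketone: five-membered ring trans-fused to ring A, cis-fused to ring B | c1ccccc1COCO[C@@H]1[C@H](O[Si](C)(C)C(C)(C)C)[C@@H]([C@@H](O[Si](CC)(CC)CC)C#C[Si](C)(C)C)[C@@]2(O)CC(=O)[C@@H]4CC5(OCCO5)C(C)(C)[C@@H]1[C@@]24C | intermediate
20 | 9-O-benzyloxymethyl ether of 19 | c1ccccc1COCO[C@@H]1[C@H](O[Si](C)(C)C(C)(C)C)[C@@H]([C@@H](O[Si](CC)(CC)CC)C#C[Si](C)(C)C)[C@@]2(OCOCc3ccccc3)CC(=O)[C@@H]4CC5(OCCO5)C(C)(C)[C@@H]1[C@@]24C | intermediate
21 | 11-trifluoroacetyl 12-ketone, drawn as its chelated enol | c1ccccc1COCO[C@@H]1[C@H](O[Si](C)(C)C(C)(C)C)[C@@H]([C@@H](O[Si](CC)(CC)CC)C#C[Si](C)(C)C)[C@@]2(OCOCc3ccccc3)/C(=C(/O)C(F)(F)F)C(=O)[C@@H]4CC5(OCCO5)C(C)(C)[C@@H]1[C@@]24C | intermediate (not isolated)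
22 | tricyclic 11-diazo-12-ketone (trans-hydrindanone on the cis-decalin) | c1ccccc1COCO[C@@H]1[C@H](O[Si](C)(C)C(C)(C)C)[C@@H]([C@@H](O[Si](CC)(CC)CC)C#C[Si](C)(C)C)[C@@]2(OCOCc3ccccc3)C(=[N+]=[N-])C(=O)[C@@H]4CC5(OCCO5)C(C)(C)[C@@H]1[C@@]24C | intermediate
23 | cyclobutylidene ketene at C11 | c1ccccc1COCO[C@@H]1[C@H](O[Si](C)(C)C(C)(C)C)[C@@H]([C@@H](O[Si](CC)(CC)CC)C#C[Si](C)(C)C)[C@@]2(OCOCc3ccccc3)C(=C=O)[C@@H]4CC5(OCCO5)C(C)(C)[C@@H]1[C@@]24C | intermediate (not isolated)
24 | trans-fused cyclobutane C11 methyl ester (H11 cis to O9) | c1ccccc1COCO[C@@H]1[C@H](O[Si](C)(C)C(C)(C)C)[C@@H]([C@@H](O[Si](CC)(CC)CC)C#C[Si](C)(C)C)[C@@]2(OCOCc3ccccc3)[C@@H](C(=O)OC)[C@@H]4CC5(OCCO5)C(C)(C)[C@@H]1[C@@]24C | intermediate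
25 | 11-hydroxy methyl ester, 11-OH cis to O9 | c1ccccc1COCO[C@@H]1[C@H](O[Si](C)(C)C(C)(C)C)[C@@H]([C@@H](O[Si](CC)(CC)CC)C#C[Si](C)(C)C)[C@@]2(OCOCc3ccccc3)[C@@](O)(C(=O)OC)[C@@H]4CC5(OCCO5)C(C)(C)[C@@H]1[C@@]24C | intermediate
26 | terminal alkyne 11-hydroxy ester | c1ccccc1COCO[C@@H]1[C@H](O[Si](C)(C)C(C)(C)C)[C@@H]([C@@H](O[Si](CC)(CC)CC)C#C)[C@@]2(OCOCc3ccccc3)[C@@](O)(C(=O)OC)[C@@H]4CC5(OCCO5)C(C)(C)[C@@H]1[C@@]24C | intermediate
27 | 11-hydroxy 11-carbaldehyde with terminal alkyne | c1ccccc1COCO[C@@H]1[C@H](O[Si](C)(C)C(C)(C)C)[C@@H]([C@@H](O[Si](CC)(CC)CC)C#C)[C@@]2(OCOCc3ccccc3)[C@@](O)(C=O)[C@@H]4CC5(OCCO5)C(C)(C)[C@@H]1[C@@]24C | intermediate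
28 | tetracyclic 11,12-cis-diol with 13-ethylidene (methyl cis to C12) and 14-triethylsilyloxy | c1ccccc1COCO[C@@H]1[C@H](O[Si](C)(C)C(C)(C)C)[C@H]2[C@@H](O[Si](CC)(CC)CC)/C(=C/C)[C@H](O)[C@@]3(O)[C@@H]4CC5(OCCO5)C(C)(C)[C@@H]1[C@@]4(C)[C@@]23OCOCc1ccccc1 | intermediate
29 | spiro-cyclopropane, C17 cis to 12-OH, 15-methyl toward C12 | c1ccccc1COCO[C@@H]1[C@H](O[Si](C)(C)C(C)(C)C)[C@H]2[C@@H](O[Si](CC)(CC)CC)[C@]3(C[C@@H]3C)[C@H](O)[C@@]3(O)[C@@H]4CC5(OCCO5)C(C)(C)[C@@H]1[C@@]4(C)[C@@]23OCOCc1ccccc1 | intermediate
30 | 6,9,11,12-tetraol | O[C@@H]1[C@H](O[Si](C)(C)C(C)(C)C)[C@H]2[C@@H](O[Si](CC)(CC)CC)[C@]3(C[C@@H]3C)[C@H](O)[C@@]3(O)[C@@H]4CC5(OCCO5)C(C)(C)[C@@H]1[C@@]4(C)[C@@]23O | intermediate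
31 | 6,12-diacetate | CC(=O)O[C@@H]1[C@H](O[Si](C)(C)C(C)(C)C)[C@H]2[C@@H](O[Si](CC)(CC)CC)[C@]3(C[C@@H]3C)[C@H](OC(C)=O)[C@@]3(O)[C@@H]4CC5(OCCO5)C(C)(C)[C@@H]1[C@@]4(C)[C@@]23O | intermediate
32 | 14-alcohol | CC(=O)O[C@@H]1[C@H](O[Si](C)(C)C(C)(C)C)[C@H]2[C@@H](O)[C@]3(C[C@@H]3C)[C@H](OC(C)=O)[C@@]3(O)[C@@H]4CC5(OCCO5)C(C)(C)[C@@H]1[C@@]4(C)[C@@]23O | intermediate
33 | 14-ketone, 7-O-silyl, 3-dioxolane | CC(=O)O[C@@H]1[C@H](O[Si](C)(C)C(C)(C)C)[C@H]2C(=O)[C@]3(C[C@@H]3C)[C@H](OC(C)=O)[C@@]3(O)[C@@H]4CC5(OCCO5)C(C)(C)[C@@H]1[C@@]4(C)[C@@]23O | intermediate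
34 | CNP0157858.2 | CC(=O)O[C@@H]1[C@H](O)[C@H]2C(=O)[C@]3(C[C@@H]3C)[C@H](OC(C)=O)[C@@]3(O)[C@@H]4CC(=O)C(C)(C)[C@@H]1[C@@]4(C)[C@@]23O | target

## Step count and least certain steps

Total step count: 27. Longest linear sequence: 27 steps (1 → 34); 3 and 12 enter as purchased materials.

Step 17 (key step). The most likely failure is diversion of the excited diazo ketone into chemistry that does not rearrange: O–H insertion into methanol, C–H insertion into the neighbouring benzyloxymethyl group, or secondary photolysis. The strain of the trans-fused cyclobutane raises the cost of the shift and makes these more competitive. The fallback is a base-induced semibenzilic (quasi-Favorskii) contraction, which makes the same C1–C11 bond without a carbene. It sets out from 20: kinetic enolisation with LiN(SiMe3)2 and quenching with N-bromosuccinimide would give the 11-bromo-12-ketone F1 (bromine on the exo face). NaOMe in MeOH at 0 °C would add to C12, and the tetrahedral intermediate would expel bromide as C1 shifts, returning to the route with the C11 epimer of 24. Its weakness is the exposure of C1–H to methoxide.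

Step 2. The cis-methyl group of the diene makes the s-cis conformer scarce, so the reaction may be slow, and a slow reaction is likely to lose enantioselectivity or to drift into a stepwise Michael addition with aromatisation of the quinone. The fallback gives up catalytic control: from 2 and 3, stoichiometric BF3·OEt2 at −78 °C should give the racemic adduct with the same regiochemistry, and the enantiomers would be separated on a chiral stationary phase. The unwanted mirror-image adduct F2 is removed and the route is rejoined at 4.

Step 5. The hydrazone has to be metallated at C7 next to an enolate that the same base creates at C8/C9. Incomplete polyanion formation, or metallation at C5 with loss of the ring-fusion configuration, are the likely problems. The fallback replaces the hydrazone by a stereochemically enforced syn-elimination. From 5, NaBH4 at −78 °C should reduce the less hindered C6 carbonyl from the convex face to the alcohol F3, with the hydroxyl trans to H5. Methyl N-(triethylammoniosulfonyl)carbamate can then abstract only a cis hydrogen on C7, giving 7.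

Step 14. Proton transfer may outrun ring closure. C9 lies between a quaternary and a branched carbon, and the enolate must reach it across a trans-diequatorial relationship, so equilibration of the enolate to C1 or C8 (epimerisation) or reversal of the aldol are the main risks. The fallback generates the enolate reductively and regiospecifically. From 18, LiN(SiMe3)2/Me3SiCl would give the kinetic silyl enol ether F4, and N-bromosuccinimide would convert it into the bromomethyl ketone F5. SmI2 in THF at −78 °C would then form the trivalent samarium enolate at C11 under non-basic conditions (Reformatsky-type aldol), chelated to the C9 carbonyl, and close to 19.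

Step 21. Direct methyl transfer from zinc to the hindered aldehyde, stalled transmetalation at nickel, or loss of chelation (and with it the C12 configuration) are the likely failures. The fallback separates ring closure from methylation. From 27, after deprotonation of the 11-OH with nBuLi, a divalent zirconocene equivalent (Cp2ZrCl2, 2 nBuLi, THF, −78 °C → rt) should join alkyne and aldehyde in an oxazirconacyclopentene. Iodinolysis (I2) would give the vinyl iodide F6 with iodine cis to C12, and Negishi coupling (MeZnCl, Pd(PPh3)4) would replace iodine by methyl with retention, returning to the route at 28.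

## Further compounds

F1 | step 17 | 11-bromo-12-ketone, bromine cis to O9 | c1ccccc1COCO[C@@H]1[C@H](O[Si](C)(C)C(C)(C)C)[C@@H]([C@@H](O[Si](CC)(CC)CC)C#C[Si](C)(C)C)[C@@]2(OCOCc3ccccc3)[C@H](Br)C(=O)[C@@H]4CC5(OCCO5)C(C)(C)[C@@H]1[C@@]24C
F2 | step 2 | mirror image of adduct 4 | O=C1C(OC)=CC(=O)[C@]2(C)CC=C(O[Si](C(C)C)(C(C)C)C(C)C)C(C)(C)[C@H]12
F3 | step 5 | 6-hydroxy-9-ketone, hydroxyl trans to H5 | O[C@H]1CCC(=O)[C@@]2(C)CC=C(O[Si](C(C)C)(C(C)C)C(C)C)C(C)(C)[C@@H]12
F4 | step 14 | kinetic trimethylsilyl enol ether of the C1 acetyl group | c1ccccc1COCO[C@@H]1[C@H](O[Si](C)(C)C(C)(C)C)[C@@H]([C@@H](O[Si](CC)(CC)CC)C#C[Si](C)(C)C)C(=O)[C@@]2(C)[C@H](C(=C)O[Si](C)(C)C)CC3(OCCO3)C(C)(C)[C@@H]12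
F5 | step 14 | C1 bromoacetyl compound | c1ccccc1COCO[C@@H]1[C@H](O[Si](C)(C)C(C)(C)C)[C@@H]([C@@H](O[Si](CC)(CC)CC)C#C[Si](C)(C)C)C(=O)[C@@]2(C)[C@H](C(=O)CBr)CC3(OCCO3)C(C)(C)[C@@H]12
F6 | step 21 | tetracyclic 13-(iodomethylidene) allylic alcohol, iodine cis to C12 | c1ccccc1COCO[C@@H]1[C@H](O[Si](C)(C)C(C)(C)C)[C@H]2[C@@H](O[Si](CC)(CC)CC)/C(=C/I)[C@H](O)[C@@]3(O)[C@@H]4CC5(OCCO5)C(C)(C)[C@@H]1[C@@]4(C)[C@@]23OCOCc1ccccc1
A1 | alternative 1 | 6,7-seco dialdehyde with formyl groups on C5 and C8 | O=C[C@H]1[C@H](O[Si](C)(C)C(C)(C)C)[C@]2(C[C@@H]2C)[C@H](OC(C)=O)[C@@]2(O)[C@@H]3CC(=O)C(C)(C)[C@@H](C=O)[C@@]3(C)[C@@]12O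
A2 | alternative 1 | tetracyclic 6,7-diol with C14 silyl ether | O[C@@H]1[C@H](O)[C@H]2[C@H](O[Si](C)(C)C(C)(C)C)[C@]3(C[C@@H]3C)[C@H](OC(C)=O)[C@@]3(O)[C@@H]4CC(=O)C(C)(C)[C@@H]1[C@@]4(C)[C@@]23O
A3 | alternative 2 | C14 dienone tethered to the 1-siloxy-2-methylcyclobutene | COC(=O)C(C)(C)/C=C/C=C/C(=O)[C@]1(C[C@@H]1C)[C@@H]2OC(C)(C)O[C@@]23[C@H](CO[Si](C)(C)C(C)(C)C)C(C)=C3O[Si](C)(C)C(C)(C)C
A4 | alternative 2 | ring B cyclohexene fused to ring C and the cyclobutane | C1=C[C@H]2C(=O)[C@]3(C[C@@H]3C)[C@@H]5OC(C)(C)O[C@@]56[C@H](CO[Si](C)(C)C(C)(C)C)[C@@](C)([C@H]1C(C)(C)C(=O)OC)[C@@]26O[Si](C)(C)C(C)(C)C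
A5 | alternative 3 | 12,13-epoxide with cyclobutanol fused at C13–C14 | CC(=O)O[C@@H]1[C@H](O[Si](CC)(CC)CC)[C@H]2[C@]5(O)[C@]6(C[C@@H]5C)O[C@@H]6[C@@]3(O[Si]9(C(C)(C)C)C(C)(C)C)[C@@H]4CC(=O)C(C)(C)[C@@H]1[C@@]4(C)[C@@]23O9
A6 | alternative 3 | spirocyclopropyl C14 ketone with free C12 hydroxyl | CC(=O)O[C@@H]1[C@H](O[Si](CC)(CC)CC)[C@H]2C(=O)[C@]3(C[C@@H]3C)[C@H](O)[C@@]3(O[Si]9(C(C)(C)C)C(C)(C)C)[C@@H]4CC(=O)C(C)(C)[C@@H]1[C@@]4(C)[C@@]23O9
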